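**Plan**
- Ring B (C5–C10) is a cyclohexene whose C7=C8 bond carries the C8 methyl and lies between C9 (bearing the C11–C16 chain) and the quaternary C10 next to C5–H. This is the retron of a [4+2] between a C6=C7(OSi)–C8(Me)=C9 diene and a C5=C10 enal, so the retrosynthesis cuts C5–C6 and C9–C10.
- Before that, ring A is cut at C2=C3 (aldol condensation), C3–C4 and C1–C2 (one-carbon additions), C4–C19 (methoxymethylenation) and C4–C18 (methylation). The diene is cut at C8=C9 (Wittig) back to an aldehyde from (R)-citronellic acid.
- Forward order: chain and diene, then ring B by catalytic enantioselective cycloaddition, then ring A by intramolecular aldol condensation, then C4, C2 and C3. An enol triflate at C7 stands in for the C7=C8 alkene until the last step.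
- Stereochemistry: C13 from (R)-citronellic acid; C5 and C10 from the chiral oxazaborolidinium catalyst and the E dienophile; C9 from the cycloaddition topology; C4 by methylation anti to the C10 methyl; C2 and C3 by OsO4 addition anti to the two axial groups.

Key step: step 6

Remark: atoms are numbered as in labdanes (rings A and B C1–C10, chain C11–C16, C17 on C8, C18 methyl and C19 formyl on C4, C20 on C10), and (R)-citronellic acid is taken as commercially available in high enantiomeric purity.

**Step 1**
Reactants: 1 (R)-3,7-dimethyloct-6-enoic acid [(R)-citronellic acid]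
Product: 2 tert-butyl (R)-3,7-dimethyloct-6-enoate
Conditions: Boc2O, t-BuOH, 4-(dimethylamino)pyridine (cat.), THF, 23 → 40 °C
Reagents that add atoms: tert-butanol CC(C)(C)O; di-tert-butyl dicarbonate CC(C)(C)OC(=O)OC(=O)OC(C)(C)C
Why: Mixed-anhydride esterification through the acylpyridinium gives the tert-butyl ester without touching the alkene or C13, and this ester keeps C15 at its final oxidation level through all later bases, ylides and Grignard reagents.

**Step 2**
Reactants: 2 tert-butyl (R)-3,7-dimethyloct-6-enoate
Product: 3 tert-butyl (R)-3-methyl-6-oxohexanoate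
Conditions: O3, CH2Cl2, −78 °C; then Me2S, −78 → 23 °C
Reagents that add atoms: ozone [O-][O+]=O
Why: Ozonolysis with reductive work-up cleaves the only alkene to the aldehyde (C11) and acetone, leaving the ester and the stereocentre alone.

**Step 3**
Reactants: 4 3-bromobutan-2-one
Product: 6 ylide 3-(triphenylphosphoranylidene)butan-2-one, via phosphonium bromide 5 (not isolated)
Conditions: PPh3, toluene, 80 °C; then NaOH (aq), CH2Cl2, 23 °C
Reagents that add atoms: triphenylphosphine c1ccc(cc1)P(c1ccccc1)c1ccccc1
Why: SN2 quaternisation of the phosphine by the α-bromo ketone followed by deprotonation of the salt is the standard preparation of a stabilised acyl ylide.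

**Step 4**
Reactants: 3 tert-butyl (R)-3-methyl-6-oxohexanoate; 6 3-(triphenylphosphoranylidene)butan-2-one
Product: 7 tert-butyl (R,E)-3,7-dimethyl-8-oxonon-6-enoate
Conditions: toluene, 90 °C
Reagents that add atoms: none
Why: Wittig olefination with a stabilised α-methyl acyl ylide gives the E trisubstituted enone under thermodynamic control, which fixes the geometry of the future C8=C9 diene terminus.

**Step 5**
Reactants: 7 tert-butyl (R,E)-3,7-dimethyl-8-oxonon-6-enoate
Product: 8 tert-butyl (R,E)-3,7-dimethyl-8-(triisopropylsilyloxy)nona-6,8-dienoate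
Conditions: i-Pr3SiOSO2CF3, Et3N, CH2Cl2, −78 → 0 °C
Reagents that add atoms: triisopropylsilyl trifluoromethanesulfonate CC(C)[Si](C(C)C)(C(C)C)OS(=O)(=O)C(F)(F)F
Why: Soft enolisation (O-silylation of the enone, then amine deprotonation of the acetyl methyl group) gives the cross-conjugated 2-silyloxy diene without touching the ester α-protons, and the bulky silyl group is chosen to survive the acidic cycloaddition catalyst.

**Step 6**
Reactants: 8 tert-butyl (R,E)-3,7-dimethyl-8-(triisopropylsilyloxy)nona-6,8-dienoate; 9 ethyl (E)-3-methyl-4-oxobut-2-enoate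
Product: 10 ethyl (1S,5R,6S)-5-[(3R)-5-tert-butoxy-3-methyl-5-oxopentyl]-6-formyl-4,6-dimethyl-3-(triisopropylsilyloxy)cyclohex-3-ene-1-carboxylate
Conditions: (R)-3,3-diphenyl-1-(o-tolyl)tetrahydro-1H,3H-pyrrolo[1,2-c][1,3,2]oxazaborole (20 mol%), HN(SO2CF3)2 (18 mol%), CH2Cl2, −78 → −40 °C
Reagents that add atoms: none
Why: The N-protonated oxazaborolidine binds the formyl oxygen of 9 (boron coordination backed by a formyl C–H···O contact), so the enal is most electrophilic at C5 and the enol-silane terminus C6 of 8 attacks there first, with C9–C10 closing in the same concerted but asynchronous [4+2] event; the closest known reaction type is the cationic-oxazaborolidine-catalysed Diels–Alder reaction of 2-silyloxy dienes with 2-methyl-substituted enals. Ring B is closed by an intermolecular, suprafacial six-membered cycloaddition without a tether. C10 and C5 are set together by the catalyst, one phenyl group of which shields one face of the bound s-trans enal so that the diene adds to the open face (the R catalyst is the enantiomer expected to give 10S,5S), and their trans formyl/ester relation is fixed by the E geometry of 9. C9 is set by topology: the E diene terminus together with the formyl-exo/ester-endo arrangement expected for an α-methyl enal places C11 cis to the C10 methyl group. The step needs complete regiocontrol, which is secured because the C7 silyloxy group and the C9 alkyl group both make C6 the nucleophilic terminus. The remote C13 centre cannot interfere, so the diastereomer ratio should simply mirror the enantioselectivity of the catalyst.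

**Step 7**
Reactants: 10 cycloadduct (C7 enol silane)
Product: 11 ethyl (1S,5R,6S)-5-[(3R)-5-tert-butoxy-3-methyl-5-oxopentyl]-6-formyl-4,6-dimethyl-3-(trifluoromethylsulfonyloxy)cyclohex-3-ene-1-carboxylate
Conditions: CsF, PhN(SO2CF3)2, DME, 23 °C
Reagents that add atoms: N-phenylbis(trifluoromethanesulfonimide) O=S(=O)(N(c1ccccc1)S(=O)(=O)C(F)(F)F)C(F)(F)F
Why: Fluoride releases the enolate regiospecifically at C7–C8 and the triflimide traps it on oxygen before it can equilibrate (enol silane to enol triflate exchange), giving an electron-poor latent C7=C8 alkene that tolerates acid, ylides and OsO4.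

**Step 8**
Reactants: 11 C7 enol triflate aldehyde
Product: 12 the 6-(2-methoxyethenyl) analogue of 11 (C10–CH=CH–OMe in place of C10–CHO; E/Z mixture; ring and chain configuration unchanged)
Conditions: Ph3P(CH2OMe)Cl, KN(SiMe3)2, THF, 0 °C; then 11, −78 → 0 °C
Reagents that add atoms: (methoxymethyl)triphenylphosphonium chloride COC[P+](c1ccccc1)(c1ccccc1)c1ccccc1.[Cl-]
Why: Wittig methoxymethylenation adds C2 to the non-enolisable neopentyl aldehyde as a masked aldehyde, while both esters and the enol triflate are inert to the ylide at this temperature.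

**Step 9**
Reactants: 12 enol ether ethyl ester
Product: 13 the N-methoxy-N-methylamide of 12 (C4 carboxamide in place of the ethyl ester)
Conditions: MeNH(OMe)·HCl, i-PrMgCl, THF, −20 → 0 °C
Reagents that add atoms: N,O-dimethylhydroxylamine hydrochloride CNOC.Cl
Why: Aminolysis by the chloromagnesium amide of N,O-dimethylhydroxylamine converts the ethyl ester into the Weinreb amide, whereas the tert-butyl ester does not undergo this acyl substitution and the enol triflate does not react with magnesium reagents without a transition-metal catalyst.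

**Step 10**
Reactants: 13 Weinreb amide
Product: 14 methyl ketone (C5–C4(=O)–C3H3) still carrying the C1=C2 enol ether and the C7 enol triflate
Conditions: MeMgBr, THF, −20 → 0 °C; then NH4Cl (aq)
Reagents that add atoms: methylmagnesium bromide C[Mg]Br
Why: Weinreb ketone synthesis adds C3 as a methyl group and stops at the ketone because the chelated tetrahedral intermediate only collapses on work-up, the hindered tert-butyl ester being left alone at this temperature.

**Step 11**
Reactants: 14 methyl ketone enol ether
Product: 16 trans-fused ring-A enone (C2=C3–C4=O) carrying the C7 enol triflate and the C9 chain, via keto aldehyde 15 (not isolated)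
Conditions: 1 M HCl, THF, 23 °C; extraction, then dibenzylammonium trifluoroacetate, toluene, 50 °C
Reagents that add atoms: none
Why: Enol ether hydrolysis frees the C2 aldehyde and the ammonium-salt-mediated intramolecular aldol condensation (6-enolendo-exo-trig, the only six-membered closure available) forms ring A, with the trans fusion following from the trans C1/C4 groups of 10 and being the favoured epimer at the enolisable C5.

**Step 12**
Reactants: 16 ring-A enone
Product: 18 conjugated enal (C19HO on C4 and C3=C4), via dienol ether 17 (not isolated)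
Conditions: Ph3P(CH2OMe)Cl, KN(SiMe3)2, THF, 0 → 23 °C; then 2 M HCl (aq), 23 °C
Reagents that add atoms: (methoxymethyl)triphenylphosphonium chloride COC[P+](c1ccccc1)(c1ccccc1)c1ccccc1.[Cl-]; water O
Why: Wittig methoxymethylenation of the C4 ketone adds C19 and hydrolysis of the 1-methoxy diene by protonation at C2 gives the conjugated enal, C5 being safe because it is not vinylogously acidic.

**Step 13**
Reactants: 18 conjugated enal
Product: 19 C4-quaternary β,γ-unsaturated aldehyde (C4 methyl trans and C4 formyl cis to the C10 methyl, with C2=C3)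
Conditions: KOC(CH3)3, THF, −78 → −20 °C; then MeI, −78 → 0 °C
Reagents that add atoms: iodomethane CI
Why: γ-Deprotonation at C2 gives the extended dienolate, which is methylated at its α-carbon (deconjugative α-alkylation of an enal) from the face opposite the axial C10 methyl group, so that C4 becomes quaternary with the formyl group cis to C20 and the alkene moves to C2=C3.

**Step 14**
Reactants: 19 C2=C3 alkene aldehyde
Product: 20 2,3-cis-diol (both hydroxyl groups trans to the C10 methyl)
Conditions: OsO4 (4 mol%), N-methylmorpholine N-oxide, acetone/H2O, 0 → 23 °C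
Reagents that add atoms: osmium tetroxide O=[Os](=O)(=O)=O; N-methylmorpholine N-oxide C[N+]1([O-])CCOCC1; water O
Why: Upjohn syn-dihydroxylation occurs only at C2=C3, because the enol triflate is too electron-poor, and from the face opposite the axial C20 methyl and C4 formyl groups, which sets C2 and C3.

**Step 15**
Reactants: 20 2,3-diol
Product: 21 2-acetate 3-alcohol (tert-butyl ester and C7 enol triflate retained)
Conditions: Ac2O (1.2 equiv), pyridine, CH2Cl2, 0 °C
Reagents that add atoms: acetic anhydride CC(=O)OC(C)=O
Why: Acylation is kinetically selective for the equatorial C2 hydroxyl over the axial C3 hydroxyl next to the quaternary C4 (steric differentiation within a cis-diol on a trans-decalin).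

**Step 16**
Reactants: 21 tert-butyl ester
Product: 22 C15 carboxylic acid still carrying the C7 enol triflate
Conditions: CF3CO2H, CH2Cl2, 0 → 23 °C; then NaHCO3 (aq) wash and acidification
Reagents that add atoms: none
Why: Acidolysis of the tert-butyl ester (loss of isobutene through the tert-butyl cation) frees the acid while the acid-stable enol triflate still masks the acid-sensitive C7=C8 alkene, and acetate, aldehyde and alcohol survive.

**Step 17**
Reactants: 22 enol triflate acid
Product: 23 (2S,3R,4S,5S,9R,10S,13R)-2-acetoxy-3-hydroxy-19-oxolabd-7-en-15-oic acid (target)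
Conditions: Pd(OAc)2 (10 mol%), PPh3 (20 mol%), HCO2H, n-Bu3N, DMF, 60 °C
Reagents that add atoms: none
Why: Oxidative addition of the enol triflate to zerovalent palladium formed in situ, formate exchange, decarboxylation and reductive elimination replace the triflate by hydrogen without moving the double bond (palladium-catalysed formate reduction of enol triflates), under buffered conditions that spare acid, acetate, alcohol and aldehyde.

**Compound list**
1 | (R)-3,7-dimethyloct-6-enoic acid | CC(C)=CCC[C@@H](C)CC(=O)O | starting material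
2 | tert-butyl (R)-3,7-dimethyloct-6-enoate | CC(C)=CCC[C@@H](C)CC(=O)OC(C)(C)C | intermediate
3 | tert-butyl (R)-3-methyl-6-oxohexanoate | O=CCC[C@@H](C)CC(=O)OC(C)(C)C | intermediate
4 | 3-bromobutan-2-one (racemic) | CC(Br)C(C)=O | starting material
5 | (3-oxobutan-2-yl)triphenylphosphonium bromide | CC(=O)C(C)[P+](c1ccccc1)(c1ccccc1)c1ccccc1.[Br-] | intermediate
6 | 3-(triphenylphosphoranylidene)butan-2-one | CC(=O)C(C)=P(c1ccccc1)(c1ccccc1)c1ccccc1 | intermediate
7 | tert-butyl (R,E)-3,7-dimethyl-8-oxonon-6-enoate | CC(=O)/C(C)=C/CC[C@@H](C)CC(=O)OC(C)(C)C | intermediate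
8 | tert-butyl (R,E)-3,7-dimethyl-8-(triisopropylsilyloxy)nona-6,8-dienoate | C=C(O[Si](C(C)C)(C(C)C)C(C)C)/C(C)=C/CC[C@@H](C)CC(=O)OC(C)(C)C | intermediate
9 | ethyl (E)-3-methyl-4-oxobut-2-enoate | CCOC(=O)/C=C(C)/C=O | starting material
10 | ethyl (1S,5R,6S)-5-[(3R)-5-tert-butoxy-3-methyl-5-oxopentyl]-6-formyl-4,6-dimethyl-3-(triisopropylsilyloxy)cyclohex-3-ene-1-carboxylate | O=C[C@@]1(C)[C@H](CC[C@@H](C)CC(=O)OC(C)(C)C)C(C)=C(O[Si](C(C)C)(C(C)C)C(C)C)C[C@@H]1C(=O)OCC | intermediate
11 | ethyl (1S,5R,6S)-5-[(3R)-5-tert-butoxy-3-methyl-5-oxopentyl]-6-formyl-4,6-dimethyl-3-(trifluoromethylsulfonyloxy)cyclohex-3-ene-1-carboxylate | O=C[C@@]1(C)[C@H](CC[C@@H](C)CC(=O)OC(C)(C)C)C(C)=C(OS(=O)(=O)C(F)(F)F)C[C@@H]1C(=O)OCC | intermediate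
12 | 6-(2-methoxyethenyl) analogue of 11 (E/Z mixture) | COC=C[C@@]1(C)[C@H](CC[C@@H](C)CC(=O)OC(C)(C)C)C(C)=C(OS(=O)(=O)C(F)(F)F)C[C@@H]1C(=O)OCC | intermediate
13 | N-methoxy-N-methylamide corresponding to 12 | COC=C[C@@]1(C)[C@H](CC[C@@H](C)CC(=O)OC(C)(C)C)C(C)=C(OS(=O)(=O)C(F)(F)F)C[C@@H]1C(=O)N(C)OC | intermediate
14 | methyl ketone corresponding to 13 (acetyl on C5) | COC=C[C@@]1(C)[C@H](CC[C@@H](C)CC(=O)OC(C)(C)C)C(C)=C(OS(=O)(=O)C(F)(F)F)C[C@@H]1C(C)=O | intermediate
15 | keto aldehyde (C10–CH2–CHO and C5–acetyl) | O=CC[C@@]1(C)[C@H](CC[C@@H](C)CC(=O)OC(C)(C)C)C(C)=C(OS(=O)(=O)C(F)(F)F)C[C@@H]1C(C)=O | intermediate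
16 | trans-fused ring-A enone (C2=C3–C4=O) with C7 enol triflate | O=C1C=CC[C@@]2(C)[C@H](CC[C@@H](C)CC(=O)OC(C)(C)C)C(C)=C(OS(=O)(=O)C(F)(F)F)C[C@H]12 | intermediate
17 | dienol ether (C19H(OMe)=C4–C3=C2; E/Z mixture) | COC=C1C=CC[C@@]2(C)[C@H](CC[C@@H](C)CC(=O)OC(C)(C)C)C(C)=C(OS(=O)(=O)C(F)(F)F)C[C@H]12 | intermediate
18 | conjugated enal (C4-formyl, C3=C4) | O=CC1=CCC[C@@]2(C)[C@H](CC[C@@H](C)CC(=O)OC(C)(C)C)C(C)=C(OS(=O)(=O)C(F)(F)F)C[C@H]12 | intermediate
19 | C4-methyl C4-formyl Δ2 alkene (formyl cis to C20) | O=C[C@]1(C)C=CC[C@@]2(C)[C@H](CC[C@@H](C)CC(=O)OC(C)(C)C)C(C)=C(OS(=O)(=O)C(F)(F)F)C[C@H]12 | intermediate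
20 | 2,3-cis-diol (both OH trans to C20) | O[C@H]1C[C@@]2(C)[C@H](CC[C@@H](C)CC(=O)OC(C)(C)C)C(C)=C(OS(=O)(=O)C(F)(F)F)C[C@@H]2[C@](C)(C=O)[C@H]1O | intermediate
21 | 2-acetate of 20 | CC(=O)O[C@H]1C[C@@]2(C)[C@H](CC[C@@H](C)CC(=O)OC(C)(C)C)C(C)=C(OS(=O)(=O)C(F)(F)F)C[C@@H]2[C@](C)(C=O)[C@H]1O | intermediate
22 | C15 acid of 21 (C7 enol triflate retained) | CC(=O)O[C@H]1C[C@@]2(C)[C@H](CC[C@@H](C)CC(=O)O)C(C)=C(OS(=O)(=O)C(F)(F)F)C[C@@H]2[C@](C)(C=O)[C@H]1O | intermediate
23 | (2S,3R,4S,5S,9R,10S,13R)-2-acetoxy-3-hydroxy-19-oxolabd-7-en-15-oic acid | CC(=O)O[C@H]1C[C@@]2(C)[C@H](CC[C@@H](C)CC(=O)O)C(C)=CC[C@@H]2[C@](C)(C=O)[C@H]1O | target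

**Step count**
Total: 17 steps. Longest linear sequence: 16 steps (1 to 23 through steps 1, 2 and 4–17); the ylide branch adds one step.

**Steps most likely to fail**

Step 6. The formyl-exo/ester-endo topology may not dominate over the formyl-endo alternative, which would scramble C9 relative to C10 while C5 and C10 stay correct. The fallback erases C9 and resets it under substrate control. It sets out from 10 as obtained, whatever its C9 composition. Saegusa–Ito oxidation (Pd(OAc)2, MeCN/DMSO, 23 °C) converts the enol silane into the C8=C9 enone aldehyde F1. Wittig methoxymethylenation of the aldehyde under the conditions of step 8 gives the enone enol ether F2. Dissolving-metal conjugate reduction (Li, NH3/THF, t-BuOH 1 equiv, −78 °C) protonates C9 axially, so the chain becomes equatorial and cis to the C10 methyl group. After removal of ammonia the lithium enolate is trapped with PhN(SO2CF3)2, which rejoins the route at 12.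

Step 13. O-Methylation or γ-methylation of the potassium dienolate may compete with C4-alkylation, and the alkoxide may attack the enol triflate. The fallback is a metalloenamine alkylation setting out from 18. Condensation with tert-butylamine (MgSO4, CH2Cl2) gives the unsaturated aldimine F3. Deprotonation with LiN(i-Pr)2 (THF, −78 °C) and addition of MeI alkylate the azadienyl anion at C4 on the face opposite C20, giving the β,γ-unsaturated imine F4. Buffered hydrolysis (AcOH/NaOAc, THF/H2O) returns to the route at 19.

Step 12. The basic phosphorus ylide may enolise the enone at C5 in place of adding to the hindered C4 carbonyl, so that conversion stalls. The fallback is a sulfur-ylide homologation setting out from 16. Dimethylsulfonium methylide (Me3SI, KN(SiMe3)2, THF, −10 °C) adds 1,2 to give the spiro vinyl oxirane F5. MgBr2·OEt2 (CH2Cl2, −20 °C) opens it to the allylic C4 cation, and a hydride shift from C19 (Meinwald rearrangement) gives the β,γ-unsaturated aldehyde F6. This forms the same dienolate as 18 under the conditions of step 13 and so rejoins the route at 19.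

**Further compounds**
F1 | step 6 | C8=C9 enone aldehyde (ethyl 3-[(3R)-5-tert-butoxy-3-methyl-5-oxopentyl]-2-formyl-2,4-dimethyl-5-oxocyclohex-3-ene-1-carboxylate, ring centres as in 10) | O=C[C@@]1(C)C(CC[C@@H](C)CC(=O)OC(C)(C)C)=C(C)C(=O)C[C@@H]1C(=O)OCC
F2 | step 6 | C8=C9 enone with C10–CH=CH–OMe (E/Z mixture) | COC=C[C@@]1(C)C(CC[C@@H](C)CC(=O)OC(C)(C)C)=C(C)C(=O)C[C@@H]1C(=O)OCC
F3 | step 13 | N-tert-butyl aldimine of enal 18 | CC(C)(C)N=CC1=CCC[C@@]2(C)[C@H](CC[C@@H](C)CC(=O)OC(C)(C)C)C(C)=C(OS(=O)(=O)C(F)(F)F)C[C@H]12
F4 | step 13 | N-tert-butyl aldimine of aldehyde 19 | CC(C)(C)N=C[C@]1(C)C=CC[C@@]2(C)[C@H](CC[C@@H](C)CC(=O)OC(C)(C)C)C(C)=C(OS(=O)(=O)C(F)(F)F)C[C@H]12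
F5 | step 12 | spiro vinyl oxirane at C4 (C4 epimers) | C1OC12C=CC[C@@]3(C)[C@H](CC[C@@H](C)CC(=O)OC(C)(C)C)C(C)=C(OS(=O)(=O)C(F)(F)F)C[C@H]23
F6 | step 12 | β,γ-unsaturated aldehyde (C4–H, C4 epimers, C2=C3) | O=CC1C=CC[C@@]2(C)[C@H](CC[C@@H](C)CC(=O)OC(C)(C)C)C(C)=C(OS(=O)(=O)C(F)(F)F)C[C@H]12
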